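**Plan**

1. Retrosynthesis, in order: (a) the CH2–CH2 bond in the middle of the (CH2)4 tether between the ring ketone and the lactam nitrogen of the eleven-membered ring A (radical conjugate addition with loss of CO2); (b) the acyl–vinyl bond and the activated ester; (c) the N–C(=O) and N–CH bonds of pyrrolidinone ring B and the bond from its N–CH carbon to the pendant lactone ring D; (d) the aldol bond between the ethyl-bearing carbon and the O–CH carbon of the fused lactone ring C, with its ester C–O bond; (e) the bond between the C–OH carbon and the β-carbon of ring C, with the C–CH3 bond.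
2. Forward: the quaternary carbinol carbon and the ring C skeleton come first (steps 1–5), ring C closes by aldol–lactonization (7), ring B by amine condensation (9), ring D by vinylogous Mannich reaction and hydrogenation (11, 12), ring A last (17).
3. Stereochemistry: the C–OH carbon comes from L-allylglycine through a cis-2-tert-butyl-1,3-dioxolan-4-one; the β- and α-carbons of ring C from the menthyloxy acetal of the furanone; the ethyl-bearing carbon and the O–CH carbon of ring C from the (S)-benzyloxazolidinone; the N–CH carbon and the O–CH carbon of ring D from substrate control in the Mannich step; the methyl carbon of ring D from hydrogenation.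
4. Enabling feature: in ring A the ketone carbonyl lies two carbons from one end of the bond formed and the lactam nitrogen two carbons from the other. One end is therefore the β-carbon of a vinyl ketone, and the other is the carbon that carries the carboxyl group of a β-alanine unit on nitrogen, which becomes a radical on decarboxylation; the four CH2 groups carry no stereocentre.

Key step: step 17

Assumption: (5S)-5-[(1S,2R,5S)-menthyloxy]furan-2(5H)-one 5, the mirror image of the common l-menthyl reagent, is taken as purchasable; otherwise it is one acetalization from 5-hydroxyfuran-2(5H)-one and (+)-menthol.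

**Step 1**
Reactants: 1 L-allylglycine
Product: 2 (S)-2-hydroxypent-4-enoic acid
Conditions: NaNO2, 1 M H2SO4, H2O, 0 °C to rt
Reagents that add atoms: water, O
Why: Diazotization of the α-amino acid goes with net retention through the α-lactone (double inversion), so the S centre of 1 should be carried into 2.

**Step 2**
Reactants: 2 (S)-2-hydroxypent-4-enoic acid; 3 pivalaldehyde
Product: 4 (2S,5S)-2-tert-butyl-5-(prop-2-en-1-yl)-1,3-dioxolan-4-one
Conditions: TsOH·H2O (cat.), H2SO4 (cat.), pentane, reflux, Dean–Stark; chromatography to remove the trans isomer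
Reagents that add atoms: none
Why: Acid-catalysed acetalization should give mainly the cis-dioxolanone, whose new acetal centre stores the configuration of the carbinol carbon (self-regeneration of stereocentres).

**Step 3**
Reactants: 4 the cis-dioxolanone; 5 (5S)-5-(menthyloxy)furan-2(5H)-one
Product: 7 dioxolanone–lactone Michael–methylation adduct, via lithium lactone enolate 6 (not isolated)
Conditions: LiN(iPr)2, THF, −78 °C; 5, −78 °C; then MeI, DMPU, −78 to −40 °C
Reagents that add atoms: iodomethane, CI
Why: Tandem Michael addition–enolate alkylation: the enolate of 4 reacts anti to tert-butyl (sets the future C–OH carbon), the furanone is attacked anti to the menthyloxy group (sets the β-carbon of ring C), and the lactone enolate is methylated anti to the new β-substituent (sets the α-methyl carbon).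

**Step 4**
Reactants: 7 the Michael–methylation adduct
Product: 8 dimethyl acetal methyl ester
Conditions: CSA (cat.), HC(OMe)3, MeOH, 40 °C
Reagents that add atoms: methanol, CO; trimethyl orthoformate, COC(OC)OC (water scavenger, can also deliver methoxy)
Why: Acid-catalysed methanolysis (transacetalization) opens the γ-alkoxy-lactone pseudo-ester to the acetal ester, while the dioxolanone, whose carbonyl is shielded by the adjacent quaternary carbon, should stay closed.

**Step 5**
Reactants: 8 the dimethyl acetal methyl ester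
Product: 9 aldehyde ester
Conditions: LiBF4, MeCN/H2O (50:1), rt
Reagents that add atoms: water, O
Why: Mild Lewis-acid acetal hydrolysis should free the aldehyde without epimerizing the adjacent methine or opening the dioxolanone.

**Step 6**
Reactants: 10 (S)-4-benzyl-1,3-oxazolidin-2-one; 11 butanoyl chloride
Product: 12 (S)-4-benzyl-3-butanoyl-1,3-oxazolidin-2-one
Conditions: n-BuLi, THF, −78 °C; then 11, −78 to 0 °C
Reagents that add atoms: none
Why: N-acylation of the lithiated oxazolidinone by the acid chloride gives the Evans imide.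

**Step 7**
Reactants: 9 the aldehyde ester; 12 the butanoyl imide
Product: 15 ring C lactone imide, via boron enolate 13 (not isolated), via aldol adduct 14 (not isolated)
Conditions: 12, Bu2BOTf, iPr2NEt, CH2Cl2, −78 to 0 °C; then 9, −78 to 0 °C; MeOH, pH 7 buffer, H2O2, 0 °C; then PPTS (cat.), PhMe, 60 °C
Reagents that add atoms: none
Why: The Evans syn aldol through the Z-boron enolate in a Zimmerman–Traxler chair should set the ethyl-bearing carbon (S) and the carbinol carbon (R) under auxiliary control, matched with the anti-Felkin preference of Z-enolates for this α-branched aldehyde, and acid-catalysed lactonization of the new hydroxyl onto the methyl ester closes the cis-4,5-disubstituted γ-lactone.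

**Step 8**
Reactants: 15 the ring C lactone imide
Product: 16 aldehyde (allyl cut to 2-oxoethyl)
Conditions: O3, CH2Cl2, −78 °C; then PPh3, −78 °C to rt
Reagents that add atoms: ozone, [O-][O+]=O
Why: Ozonolysis with reductive work-up cleaves the only alkene to the aldehyde.

**Step 9**
Reactants: 16 the aldehyde; 17 β-alanine tert-butyl ester hydrochloride
Product: 18 N-acyl hemiaminal (5-hydroxy lactam, both epimers at the hemiaminal carbon)
Conditions: Et3N, CH2Cl2, rt
Reagents that add atoms: none
Why: The amine adds to the aldehyde and the carbinolamine nitrogen acylates itself on the activated dioxolanone carbonyl (5-exo-trig aminolysis), which expels pivalaldehyde, frees the tertiary hydroxyl and closes ring B.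

**Step 10**
Reactants: 19 3-methylfuran-2(5H)-one
Product: 20 3-methyl-2-(triisopropylsilyloxy)furan
Conditions: iPr3SiOTf, Et3N, CH2Cl2, 0 °C
Reagents that add atoms: triisopropylsilyl trifluoromethanesulfonate, CC(C)[Si](OS(=O)(=O)C(F)(F)F)(C(C)C)C(C)C
Why: O-silylation of the butenolide dienolate gives the 2-silyloxyfuran.

**Step 11**
Reactants: 18 the N-acyl hemiaminal; 20 the silyloxyfuran
Product: 22 butenolide lactam, via N-acyliminium ion 21 (not isolated)
Conditions: BF3·OEt2, CH2Cl2, −78 °C
Reagents that add atoms: none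
Why: Vinylogous Mannich reaction: the furan should attack the N-acyliminium ion through its 5-position on the face cis to the pseudoaxial hydroxyl and anti to the bulky lactone substituent (inside-attack model for five-membered cyclic cations, 1,3-cis to oxygen), with the threo relation between N–CH and O–CH that is usual for five-membered N-acyliminium ions.

**Step 12**
Reactants: 22 the butenolide lactam
Product: 23 saturated ring D lactone
Conditions: H2 (1 atm), Pd/C, EtOAc, rt
Reagents that add atoms: none
Why: Heterogeneous hydrogenation should add to the butenolide face anti to the pyrrolidinone substituent, which places the methyl group cis to it.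

**Step 13**
Reactants: 23 the saturated imide
Product: 24 S-ethyl thioester
Conditions: EtSH, n-BuLi, THF, 0 °C; AcOH quench
Reagents that add atoms: ethanethiol, CCS
Why: Thiolate cleavage of the imide at the exocyclic carbonyl (acyl transfer) gives the thioester under weakly basic conditions that should not cause β-elimination of the lactone oxygen.

**Step 14**
Reactants: 24 the thioester
Product: 25 vinyl ketone
Conditions: CH2=CHSnBu3, Pd2(dba)3 (cat.), P(2-furyl)3, CuO2PPh2, THF, 50 °C
Reagents that add atoms: tributyl(vinyl)stannane, C=C[Sn](CCCC)(CCCC)CCCC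
Why: Liebeskind–Srogl-type ketone synthesis: zerovalent palladium inserts into the C–S bond and the monovalent copper phosphinate traps the thiolate and promotes transfer of vinyl from tin, under neutral conditions that spare the α-stereocentre and the β-acyloxy group.

**Step 15**
Reactants: 25 the vinyl ketone tert-butyl ester
Product: 26 vinyl ketone acid
Conditions: TFA/CH2Cl2 (1:4), 0 °C to rt
Reagents that add atoms: none
Why: Acidolysis of the tert-butyl ester (loss of isobutene) frees the acid without touching lactones, lactam or enone.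

**Step 16**
Reactants: 26 the vinyl ketone acid
Product: 27 N-acyloxyphthalimide
Conditions: N-hydroxyphthalimide, iPrN=C=NiPr, CH2Cl2, rt
Reagents that add atoms: N-hydroxyphthalimide, O=C1c2ccccc2C(=O)N1O
Why: Carbodiimide esterification gives the redox-active ester.

**Step 17**
Reactants: 27 the N-acyloxyphthalimide
Product: 30 CNP0221273.1, via primary alkyl radical 28 (not isolated), via cyclized α-keto radical 29 (not isolated)
Conditions: Ru(bpy)3(PF6)2 (2 mol %), Hantzsch ester (1.5 equiv), CH2Cl2, 2 mM, blue LEDs, rt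
Reagents that add atoms: none
Why: Light excites the divalent ruthenium complex, the Hantzsch ester reduces it to the monovalent state, and electron transfer to the phthalimide ester causes N–O cleavage and loss of CO2 to give radical 28 on the carbon β to the lactam nitrogen. This nucleophilic radical adds to the unsubstituted terminus of the vinyl ketone, and radical 29 is quenched by hydrogen-atom transfer from the Hantzsch ester (or by reduction and protonation). The closest known reaction types are the decarboxylative Giese reaction of N-acyloxyphthalimides and the endo radical macrocyclization of ω-haloalkyl vinyl ketones. Ring A closes in the 11-endo-trig mode. No stereocentre is formed, since both carbons joined and the α-carbon end as CH2 groups. The step needs endo regioselectivity and ring closure ahead of premature reduction or dimerization: polarity matching and the free CH2 terminus favour endo over 10-exo attack, the lactam and the cis-fused lactone hold both chain ends on one side, and high dilution keeps the bimolecular paths slow.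

**Compound list**

1 | L-allylglycine, (S)-2-aminopent-4-enoic acid | N[C@@H](CC=C)C(=O)O | starting material
2 | (S)-2-hydroxypent-4-enoic acid | O[C@@H](CC=C)C(=O)O | intermediate
3 | pivalaldehyde | CC(C)(C)C=O | starting material
4 | (2S,5S)-2-tert-butyl-5-(prop-2-en-1-yl)-1,3-dioxolan-4-one (cis) | C=CC[C@@H]1O[C@H](C(C)(C)C)OC1=O | intermediate
5 | (5S)-5-{[(1S,2R,5S)-5-methyl-2-(propan-2-yl)cyclohexyl]oxy}furan-2(5H)-one | O=C1C=C[C@H](O1)O[C@H]2C[C@@H](C)CC[C@@H]2C(C)C | starting material
6 | lithium lactone enolate of the Michael adduct of 4 and 5 | [Li+].C=CC[C@]1([C@@H]2[C@@H](O[C@H]3C[C@@H](C)CC[C@@H]3C(C)C)OC([O-])=C2)O[C@H](C(C)(C)C)OC1=O | intermediate (not isolated)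
7 | (2S,5R)-2-tert-butyl-5-[(2S,3R,4S)-2-{[(1S,2R,5S)-menthyl]oxy}-4-methyl-5-oxooxolan-3-yl]-5-(prop-2-en-1-yl)-1,3-dioxolan-4-one | C=CC[C@]1([C@@H]2[C@@H](O[C@H]3C[C@@H](C)CC[C@@H]3C(C)C)OC(=O)[C@H]2C)O[C@H](C(C)(C)C)OC1=O | intermediate
8 | methyl (2S,3R)-3-[(2S,4R)-2-tert-butyl-5-oxo-4-(prop-2-en-1-yl)-1,3-dioxolan-4-yl]-4,4-dimethoxy-2-methylbutanoate | C=CC[C@]1([C@@H]([C@H](C)C(=O)OC)C(OC)OC)O[C@H](C(C)(C)C)OC1=O | intermediate
9 | methyl (2S,3R)-3-[(2S,4R)-2-tert-butyl-5-oxo-4-(prop-2-en-1-yl)-1,3-dioxolan-4-yl]-2-methyl-4-oxobutanoate | C=CC[C@]1([C@@H]([C@H](C)C(=O)OC)C=O)O[C@H](C(C)(C)C)OC1=O | intermediate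
10 | (S)-4-benzyl-1,3-oxazolidin-2-one | O=C1N[C@@H](Cc2ccccc2)CO1 | starting material
11 | butanoyl chloride | CCCC(=O)Cl | starting material
12 | (S)-4-benzyl-3-butanoyl-1,3-oxazolidin-2-one | CCCC(=O)N1C(=O)OC[C@@H]1Cc1ccccc1 | intermediate
13 | Z-dibutylboron enolate of 12 | CC/C=C(\OB(CCCC)CCCC)N1C(=O)OC[C@@H]1Cc1ccccc1 | intermediate (not isolated)
14 | syn-aldol adduct of 13 and 9: β-hydroxy imide, (2S,3R) at the two new centres, methyl ester still open | CC[C@@H]([C@H](O)[C@H]([C@H](C)C(=O)OC)[C@@]2(CC=C)O[C@H](C(C)(C)C)OC2=O)C(=O)N3C(=O)OC[C@@H]3Cc4ccccc4 | intermediate (not isolated)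
15 | (4S)-4-benzyl-3-[(2S)-2-{(2R,3S,4S)-3-[(2S,4R)-2-tert-butyl-5-oxo-4-(prop-2-en-1-yl)-1,3-dioxolan-4-yl]-4-methyl-5-oxooxolan-2-yl}butanoyl]-1,3-oxazolidin-2-one | CC[C@@H]([C@@H]1OC(=O)[C@@H](C)[C@@H]1[C@@]2(CC=C)O[C@H](C(C)(C)C)OC2=O)C(=O)N3C(=O)OC[C@@H]3Cc4ccccc4 | intermediate
16 | aldehyde: 15 with the prop-2-en-1-yl group cut down to 2-oxoethyl | CC[C@@H]([C@@H]1OC(=O)[C@@H](C)[C@@H]1[C@@]2(CC=O)O[C@H](C(C)(C)C)OC2=O)C(=O)N3C(=O)OC[C@@H]3Cc4ccccc4 | intermediate
17 | tert-butyl 3-aminopropanoate hydrochloride (β-alanine tert-butyl ester hydrochloride) | Cl.NCCC(=O)OC(C)(C)C | starting material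
18 | N-acyl hemiaminal: tert-butyl 3-[(3R)-3,5-dihydroxy-2-oxo-3-(ring C lactone of 15)pyrrolidin-1-yl]propanoate, both C-5 epimers | CC[C@@H]([C@@H]1OC(=O)[C@@H](C)[C@@H]1[C@]2(O)CC(O)N(CCC(=O)OC(C)(C)C)C2=O)C(=O)N3C(=O)OC[C@@H]3Cc4ccccc4 | intermediate
19 | 3-methylfuran-2(5H)-one | CC1=CCOC1=O | starting material
20 | 3-methyl-2-(triisopropylsilyloxy)furan | CC1=C(O[Si](C(C)C)(C(C)C)C(C)C)OC=C1 | intermediate
21 | N-acyliminium ion from 18 | CC[C@@H]([C@@H]1OC(=O)[C@@H](C)[C@@H]1[C@]2(O)CC=[N+](CCC(=O)OC(C)(C)C)C2=O)C(=O)N3C(=O)OC[C@@H]3Cc4ccccc4 | intermediate (not isolated)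
22 | butenolide lactam: (3R,5S)-pyrrolidinone carrying (2S)-4-methyl-5-oxo-2,5-dihydrofuran-2-yl at C-5, threo | CC[C@@H]([C@@H]1OC(=O)[C@@H](C)[C@@H]1[C@]2(O)C[C@@H]([C@@H]5C=C(C)C(=O)O5)N(CCC(=O)OC(C)(C)C)C2=O)C(=O)N3C(=O)OC[C@@H]3Cc4ccccc4 | intermediate
23 | 22 with the butenolide reduced to the (2S,4S)-4-methyl-5-oxooxolan-2-yl group | CC[C@@H]([C@@H]1OC(=O)[C@@H](C)[C@@H]1[C@]2(O)C[C@@H]([C@@H]5C[C@H](C)C(=O)O5)N(CCC(=O)OC(C)(C)C)C2=O)C(=O)N3C(=O)OC[C@@H]3Cc4ccccc4 | intermediate
24 | S-ethyl thioester: 23 with the oxazolidinone replaced by SEt | CC[C@@H]([C@@H]1OC(=O)[C@@H](C)[C@@H]1[C@]2(O)C[C@@H]([C@@H]5C[C@H](C)C(=O)O5)N(CCC(=O)OC(C)(C)C)C2=O)C(=O)SCC | intermediate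
25 | vinyl ketone tert-butyl ester | CC[C@@H]([C@@H]1OC(=O)[C@@H](C)[C@@H]1[C@]2(O)C[C@@H]([C@@H]5C[C@H](C)C(=O)O5)N(CCC(=O)OC(C)(C)C)C2=O)C(=O)C=C | intermediate
26 | vinyl ketone acid | CC[C@@H]([C@@H]1OC(=O)[C@@H](C)[C@@H]1[C@]2(O)C[C@@H]([C@@H]5C[C@H](C)C(=O)O5)N(CCC(=O)O)C2=O)C(=O)C=C | intermediate
27 | N-acyloxyphthalimide of 26 | CC[C@@H]([C@@H]1OC(=O)[C@@H](C)[C@@H]1[C@]2(O)C[C@@H]([C@@H]5C[C@H](C)C(=O)O5)N(CCC(=O)ON6C(=O)c7ccccc7C6=O)C2=O)C(=O)C=C | intermediate
28 | primary alkyl radical (N–CH2–CH2 radical) | CC[C@@H]([C@@H]1OC(=O)[C@@H](C)[C@@H]1[C@]2(O)C[C@@H]([C@@H]5C[C@H](C)C(=O)O5)N(C[CH2])C2=O)C(=O)C=C | intermediate (not isolated)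
29 | cyclized α-keto radical | CC[C@@H]1C(=O)[CH]CCCN2C(=O)[C@@](O)(C[C@H]2[C@@H]2C[C@H](C)C(=O)O2)[C@@H]2[C@H]1OC(=O)[C@H]2C | intermediate (not isolated)
30 | CNP0221273.1: ethyl-bearing carbon S, O–CH of ring C R, ring-fusion CH S, methyl carbon of ring C S, carbinol carbon R, N–CH S, O–CH of ring D S, methyl carbon of ring D S | CC[C@@H]1C(=O)CCCCN2C(=O)[C@@](O)(C[C@H]2[C@@H]2C[C@H](C)C(=O)O2)[C@@H]2[C@H]1OC(=O)[C@H]2C | target

**Count and risks**

Total steps: 17. Longest linear sequence: 15 (steps 1–5, 7–9, 11–17); steps 6 and 10 prepare side reagents.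

Most likely to fail:

- **Step 17.** Premature hydrogen-atom transfer to the primary radical, or intermolecular addition, may outrun the strained 11-endo closure. The fallback closes the same bond by ring-closing metathesis and hydrogenation; it sets out from aldehyde 16 (with silyloxyfuran 20) and comes back at target 30. Aldehyde 16 is condensed with allylamine (CH2Cl2, rt) to the N-allyl hydroxy lactam F1. The vinylogous Mannich reaction with 20 (BF3·OEt2, −78 °C) should give the N-allyl butenolide lactam F2, and EtSLi the thioester F3. Coupling with allyltributylstannane (Pd2(dba)3, P(2-furyl)3, CuO2PPh2) should give the allyl ketone F4. Metathesis with (H2IMes)(PCy3)Cl2Ru=CHPh (second-generation Grubbs catalyst, CH2Cl2, high dilution) joins the two allyl groups to the macrocyclic alkene F5. Hydrogenation (H2, Pd/C) then saturates the ring alkene and the butenolide, the methyl group ending cis as in step 12, to give 30.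

- **Step 11.** Facial selectivity at the iminium carbon may be poor, or the threo preference may erode. The fallback uses auxiliary control on an acyclic imine; it sets out from aldehyde 16 (with 20) and comes back at 23. Aldehyde 16 and (R)-tert-butanesulfinamide (CuSO4, CH2Cl2) give the N-sulfinyl imine F6. Addition of 20 promoted by Me3SiOTf, expected anti to tert-butyl of the s-cis sulfinyl imine in an open transition state, should give the sulfinamide butenolide F7. HCl in dioxane removes the sulfinyl group, and after neutralization the amine closes ring B on the dioxolanone to give the N–H lactam F8. Hydrogenation gives the saturated N–H lactam F9, and conjugate addition of its N–H to tert-butyl acrylate (Cs2CO3 cat., MeCN) gives 23.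

- **Step 14.** Acyl transfer at the hindered α-branched thioester may be slow, so that protodestannylation or decay of the enone under the coupling conditions takes over. The fallback replaces the coupling by reduction, vinyl addition and oxidation; it sets out from thioester 24 and comes back at 25. Fukuyama reduction (Et3SiH, Pd/C, acetone) gives the aldehyde F10. CH2=CHMgBr (THF, −78 °C, selective for the aldehyde) gives the allylic alcohol F11 as both carbinol epimers, and Dess–Martin periodinane oxidizes it to 25.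

Further compounds
F1 | step 17 | N-allyl hydroxy lactam (18 with N-allyl in place of the ester chain) | CC[C@@H]([C@@H]1OC(=O)[C@@H](C)[C@@H]1[C@]2(O)CC(O)N(CC=C)C2=O)C(=O)N3C(=O)OC[C@@H]3Cc4ccccc4
F2 | step 17 | N-allyl butenolide lactam | CC[C@@H]([C@@H]1OC(=O)[C@@H](C)[C@@H]1[C@]2(O)C[C@@H]([C@@H]5C=C(C)C(=O)O5)N(CC=C)C2=O)C(=O)N3C(=O)OC[C@@H]3Cc4ccccc4
F3 | step 17 | N-allyl butenolide S-ethyl thioester | CC[C@@H]([C@@H]1OC(=O)[C@@H](C)[C@@H]1[C@]2(O)C[C@@H]([C@@H]5C=C(C)C(=O)O5)N(CC=C)C2=O)C(=O)SCC
F4 | step 17 | N-allyl butenolide allyl ketone | CC[C@@H]([C@@H]1OC(=O)[C@@H](C)[C@@H]1[C@]2(O)C[C@@H]([C@@H]5C=C(C)C(=O)O5)N(CC=C)C2=O)C(=O)CC=C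
F5 | step 17 | macrocyclic alkene with butenolide (didehydro precursor of 30, alkene geometry open) | CC[C@@H]1C(=O)CC=CCN2C(=O)[C@@](O)(C[C@H]2[C@@H]2C=C(C)C(=O)O2)[C@@H]2[C@H]1OC(=O)[C@H]2C
F6 | step 11 | (R)-N-tert-butanesulfinyl imine of 16 | CC[C@@H]([C@@H]1OC(=O)[C@@H](C)[C@@H]1[C@@]2(C/C=N/[S@](=O)C(C)(C)C)O[C@H](C(C)(C)C)OC2=O)C(=O)N3C(=O)OC[C@@H]3Cc4ccccc4
F7 | step 11 | sulfinamide butenolide | CC[C@@H]([C@@H]1OC(=O)[C@@H](C)[C@@H]1[C@@]2(C[C@H](N[S@](=O)C(C)(C)C)[C@@H]5C=C(C)C(=O)O5)O[C@H](C(C)(C)C)OC2=O)C(=O)N3C(=O)OC[C@@H]3Cc4ccccc4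
F8 | step 11 | N–H lactam butenolide | CC[C@@H]([C@@H]1OC(=O)[C@@H](C)[C@@H]1[C@]2(O)C[C@@H]([C@@H]5C=C(C)C(=O)O5)NC2=O)C(=O)N3C(=O)OC[C@@H]3Cc4ccccc4
F9 | step 11 | saturated N–H lactam | CC[C@@H]([C@@H]1OC(=O)[C@@H](C)[C@@H]1[C@]2(O)C[C@@H]([C@@H]5C[C@H](C)C(=O)O5)NC2=O)C(=O)N3C(=O)OC[C@@H]3Cc4ccccc4
F10 | step 14 | aldehyde from 24 | CC[C@@H]([C@@H]1OC(=O)[C@@H](C)[C@@H]1[C@]2(O)C[C@@H]([C@@H]5C[C@H](C)C(=O)O5)N(CCC(=O)OC(C)(C)C)C2=O)C=O
F11 | step 14 | allylic alcohol (both carbinol epimers) | CC[C@@H]([C@@H]1OC(=O)[C@@H](C)[C@@H]1[C@]2(O)C[C@@H]([C@@H]5C[C@H](C)C(=O)O5)N(CCC(=O)OC(C)(C)C)C2=O)C(O)C=C
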